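The numbers in the tables are calculated for substances that don't exist.

- You must choose what to do with the grey flask at 8.0 d, and that choice depends on whether the flask is still moving by then.

| setting | grey | teal | flask |
|---|---|---|---|
| L | 13 mM | 13 mM | 13 mM |
| Z | 5 mol% | 3.4 mol% | 5 mol% |
| remark | the very flask that is asked about, followed so far | run made earlier |  |
| time |  |  | 8.0 d |

| run | time / d | Q / % | L / % |
|---|---|---|---|
| grey | 0.417 | 62.3 | 6.6 |
| grey | 0.833 | 47.7 | 4.5 |
| grey | 1.25 | 39.0 | 3.3 |
| grey | 2.50 | 31.3 | 2.4 |
| grey | 5.00 | 29.9 | 3.3 |
| teal | 0.833 | 49.0 | 5.0 |
| teal | 1.67 | 35.4 | 2.6 |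
| teal | 3.00 | 30.8 | 2.7 |
| teal | 6.00 | 30.0 | 2.8 |
| teal | 10.0 | 29.5 | 2.7 |

(readings scatter by 0.3 percentage points)

- Q that was removed still counts
- additions bring no volume worth counting

- south-west: at 8.0 d add L, 50.0 % of the amount charged, then wait 4.0 d
- south-east: change nothing and wait 4.0 d more
- west: at 8.0 d add Z, 100 % of the amount charged, then wait 4.0 d
- north-west: at 8.0 d take out 90 % of the Q then present, then wait 4.0 d

1. Q, in percent of the L first charged, at 8.0 d
2. what to do for the largest gain in Q; "none" if nothing gains more than 2 percentage points (south-west / south-east / west / north-west / none)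
3. Q present, with what was taken out counted in, in percent of the L first charged, after south-west
4. Q present, with what was taken out counted in, in percent of the L first charged, after west

- The first rung is L turning into Q. By the first grey reading, at 0.417 d, c_L is down to 6.6 %, and c_L/c_Q reads 0.106, against 0.0915 at the last teal reading, so from here on c_L roughly follows c_Q.
- The next rung is c_Q sinking towards a level. The last grey reading and the last two teal readings average 29.8 %; call this the rest share, the part of the L put in that stands as Q once c_Q has stopped moving.
- Measured above that level, the grey readings of c_Q give a decay rate of 1.52 d⁻¹, a half-life of 0.458 d. Teal, with 3.4 mol% of Z against 5 mol%, reads 1.47 d⁻¹.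
- The last rung is rest. Since 8.0 d is 17.5 of those half-lives, far longer than one, control has crossed from the clock to the rest share, which chemists call thermodynamic control. My reckoning for now is therefore 29.8 %.
- Waiting gains nothing by my reckoning, and neither does Z, because the two loadings level off alike, grey at 29.9 % and teal at 30.0 %.
- I assume the rest state scales with what the flask holds, though both runs share one charge. Adding L then gains 15 percentage points.
- Taking out Q worth 26.8 % of the L charged leaves a smaller flask, which by my reckoning regains its rest state within 4.0 d, that is 8.73 half-lives. The gain is the amount taken times one minus the rest share, 19 points, more than adding L gives.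
- The forecast gave 29.8 % for now, 44.7 % for south-west, 29.8 % for west, and chose north-west, saying “At 8 d the flask is at equilibrium, with Q ≈ 29.8.”

    L + Z ⇌ Q + Z, rate k1*[L]*[Z] forward; the back reaction follows from the equilibrium constant (K = 12.0, k = 560 L mol⁻¹ h⁻¹)
    Q ⇌ G (K = 2.30, k = 0.0440 h⁻¹)
    G + Z ⇌ L + Z, rate k3*[Z]*[G] forward; the back reaction follows from the equilibrium constant (k = 1.80 L mol⁻¹ h⁻¹)

The flask gives 29.6 % at 8.0 d, and north-west is best, gaining 19 points against 15 points for south-west. The step of G turning into L has a forward half-life of 25 d at the charged concentrations, longer than 8.0 d, and it makes no difference to Q at that time. The rest share gives 44.7 % after south-west, where the flask gives 44.4 %. For a neighbour flask with 8.5 mol% of Z the rest share again says 29.8 %, and that flask holds Q at 29.6 % at 8.00 d.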